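When this flask is read at 6.0 h, the question is how long its chains are, counted over every chain begun.

L 0.050 M; Q 0.500 mM; E 5 mol%; time 6.0 h

    L + E → Z + J (k1 = 0.082 /M/s)
    L + Z → J + Z, rate k2*[Z]*[L] (k2 = 0.016 /M/s)
    Z + Q → Z.Q (k3 = 0.88 /M/s)
    Z → D (k4 = 6.1 × 10⁻⁵ /s)

- the average divides the monomer in chains by the number of chains begun, living and dead together
- run time (flask): 6.0 h

1. whether the average number of monomer units in a chain (chains begun, living or dead) reaches 6.0 by 6.0 h (yes / no)
2. average number of monomer units in a chain (chains begun, living or dead) at 6.0 h

Two chemists agree on the opening: E has a half-life of 2.82 min against the charged L and Q one of 5.25 min against the ends, both far shorter than the 3.2 h in which Z halves by dying, so chains begun come to 5 mol% of the L charged, and once each Q has capped one end, the living ends stand at 4.00% of that charge.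

The first chemist holds that these ends simply stay, which makes the loss of L pseudo-first-order, with a logarithmic fall of 0.691 by the time of reading and a length of 10.5.

The second answers that Z halves well inside the run, so the rate of L must be integrated over a decaying Z, and this has a closed form: the growth constant times the L charge times the living fraction, divided by the dying constant, comes to 0.525, and this quantity, the reach, multiplied by the part of the ends dead by then, is the logarithmic fall of L. That part is 73.2%, so the fall is 0.384, L stands at 64.7%, and the length is 7.06. The wanted length needs a fall of 0.305, which is less than that, so I, reckoning with the second chemist, say it is reached.

The forecast sides with the second chemist, answering yes with a length of 7, in a range of 6.8 to 7.2, a little below my figure, and saying “It rises steadily”.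

The flask gives yes and a length of 7.05, with L at 64.8%, so the second view stands. The first view comes close in the opening: at 0.600 h it puts L at 88.7% and the flask reads 89.4%. At the asked time L has a half-life of 22 h by growth, longer than the 3.2 h of Z by dying. Carried to 60.0 h, the reach gives a fall of 0.525 and L at 56.2%, and the flask then holds L at 56.2% with Z at 3.82 × 10⁻⁹ M.

The constants used here come from no measurement; what happens was integrated by code.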